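(The readings are simulated with constants of no real substance; noise was put on by code.)

We start from late times, with the last readings of the noon and spring runs, taken at 4.00 h.

| setting | noon | spring | flask |
|---|---|---|---|
| substrate | 0.050 M | 0.050 M | 0.050 M |
| gas | 2.5 mM (held) | 2.5 mM (held) | 2.5 mM (held) |
| free catalyst | 34 µM | 75 µM | 50 µM |
| remark | run made earlier | run made earlier |  |
| time |  |  | 6.0 h |

| run | time / h | product / % | substrate / % |
|---|---|---|---|
| noon | 0.333 | 1.5 | 97.3 |
| noon | 0.833 | 4.5 | 95.0 |
| noon | 1.50 | 8.4 | 91.5 |
| noon | 2.50 | 12.9 | 86.8 |
| noon | 4.00 | 20.7 | 80.4 |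
| spring | 0.667 | 8.5 | 93.3 |
| spring | 1.33 | 15.0 | 85.2 |
| spring | 2.00 | 23.1 | 78.0 |
| spring | 3.00 | 31.4 | 68.5 |
| spring | 4.00 | 40.6 | 60.0 |

(standard deviation of a reading: 0.5 percentage points)

- at the start none of partner is dissolved
- the numbers in the tables scatter by 0.5 percentage points (one standard deviation)
- steps thought possible: catalyst intermediate B -> free catalyst + product; substrate + catalyst intermediate A <-> catalyst intermediate B; gas <-> partner; free catalyst <-> dormant form; partner + free catalyst -> catalyst intermediate A

- the product standing at 6.0 h, as a percentage of the substrate charged
- the change that raises the amount of product at 6.0 h, in percent of the substrate charged most ("none" if none brings more than 2 percentage points) (larch / elm / ash / none)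
- amount of product at 6.0 h, in percent of the substrate charged, after elm

- larch: doubling the saturation concentration of gas, all else as stated
- elm: doubling the transfer coefficient of the gas, all else as stated
- ash: doubling the amount of free catalyst, all else as stated

Does the catalyst work once or many times? By 4.00 h the noon run has made 304 product molecules per catalyst charged and the spring run 271, so we should ask for its pace.

Does that pace hold from one charge to the other? We take the natural logarithm of substrate charged over substrate left and divide it by catalyst charge times time. Noon gives 1600 L mol⁻¹ h⁻¹ and spring 1700 L mol⁻¹ h⁻¹, a ratio of 1.06. We carry their mean, 1650 L mol⁻¹ h⁻¹, as the turnover constant, which treats substrate loss as pseudo-first-order at a given catalyst charge.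

What does it give? For the flask we reckon 39.1%, and with doubled catalyst 62.9%, so ash gains 24 percentage points. The runs never moved the gas, but the constant read from the spring run, which had more catalyst than the flask, stood within that ratio of the noon value, so we expect elm to bring little.

The forecast says 40%, ash and 40.5%, holding that “the rate is proportional to catalyst”.

The flask gives 40.7%; ash is best, with ash 28 points, larch 5.7 points and elm 0.46 points, and elm ends at 41.1%.

    catalyst intermediate B → free catalyst + product (k = 420 h⁻¹)
    substrate + catalyst intermediate A ⇌ catalyst intermediate B (K = 10.0 L mol⁻¹, k = 13000 L mol⁻¹ h⁻¹)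
    gas ⇌ partner, rate k3*(csat - [partner]) (kL = 20.0 h⁻¹)
    free catalyst ⇌ dormant form (K = 0.560, k = 0.460 h⁻¹)
    partner + free catalyst → catalyst intermediate A (k = 1.50 × 10⁵ L mol⁻¹ h⁻¹)

In the flask at 2.41 h, catalyst intermediate B falls back 3.1 times faster than it goes on. At 3.00 h catalyst intermediate A, the resting state, holds 54.3% of the catalyst, more than any other form. The substrate left in the flask gives a constant of 1740 L mol⁻¹ h⁻¹ against our 1650 L mol⁻¹ h⁻¹. For a neighbour charged with 0.020 M of substrate our constant, which holds no term for the charge, gives 39.1% again, but that neighbour reaches 52.0%, with its own constant at 2450 L mol⁻¹ h⁻¹, so ours belongs to the 0.050 M charge.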